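The substrate was the easy step: in eta, the flask you are taking over, it read 1.0% by 8.00 min, so watch the target instead.

| setting | eta | alpha | flask |
|---|---|---|---|
| substrate | 17 mM | 17 mM | 17 mM |
| temperature | 25 °C | 10 °C | 25 °C |
| remark | the very flask that is asked about, followed so far | run made earlier |  |
| time |  |  | 3.0 h |

- eta (time / min: target / %, substrate / %): 8.00: 37.8, 1.0; 20.0: 13.1, 0; 40.0: 9.4, 0.3; 60.0: 9.1, 0; 80.0: 9.5, 0; 120: 9.9, 0.3; 150: 9.3, 0.1
- alpha (time / min: target / %, substrate / %): 15.0: 31.0, 17.1; 40.0: 46.0, 0.7; 80.0: 26.7, 0; 120: 16.0, 0; 180: 11.5, 0; 240: 11.2, 0; 300: 11.2, 0.1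

(each reading ± 0.3 percentage points)

- removed target is counted in
- what was read earlier has a scatter of 0.3 percentage points, one standard deviation
- additions bring no volume worth counting

- autumn: at 3.0 h add substrate, 50.0% of the amount charged, then wait 3.0 h
- noon: at 3.0 h raise the temperature by 20 K, then wait 3.0 h
- winter: at 3.0 h take out 90% of the target then present, then wait 3.0 h
- dusk: change nothing and wait 3.0 h more

- target, in percent of the substrate first charged, at 3.0 h
- the remedy with the largest gain of target, or "none" below 2 percentage points (autumn / noon / winter / dusk / none)
- target present, with what was taken out counted in, in percent of the substrate first charged, after autumn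
- target present, with what was taken out counted in, in percent of the substrate first charged, after winter

My note for the bench: eta's target readings from 40.0 min on averaged 9.44%. I called this the standing share, the fraction of reacted substrate that stands as [target] once target and its unread partners balance. I read this as thermodynamic control, not a spent reagent. The excess over that share halved in about 4.06 min, far shorter than 3.0 h, so I expected 9.44% when you came.

Don't heat: alpha, at 10 °C, levelled higher, at 11.2%. Don't merely wait either. Autumn and winter both leave the flask at 25 °C, and there the 3.0 h wait far exceeds that half-life, so I expected the share to re-form on what remains. Autumn gives 14.2%; winter, counted in, gives 17.1%, more than autumn. I chose winter.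

The forecast differed, holding that “something is used up, a co-reagent or a turnover-limited catalyst”. It gave 9.4%, chose autumn, and put autumn at 59.4% and winter at 9.4%.

The flask gave 9.29%. The best remedy was winter, at 16.9%, a gain of 7.6 percentage points; autumn reached 14.0%, a gain of 4.7 points.

    intermediate ⇌ isomer of the product A (K = 2.50, k = 3.70 × 10⁻⁴ s⁻¹, Ea = 101 kJ mol⁻¹, ΔH = −70.0 kJ mol⁻¹)
    substrate → intermediate (k = 0.00920 s⁻¹, Ea = 72.0 kJ mol⁻¹)
    intermediate ⇌ target (K = 8.20, k = 0.00790 s⁻¹, Ea = 89.0 kJ mol⁻¹, ΔH = 0 kJ mol⁻¹)
    target ⇌ isomer of the product B (K = 9.30, k = 0.00320 s⁻¹, Ea = 92.0 kJ mol⁻¹, ΔH = 9.00 kJ mol⁻¹)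
    (constants at 25 °C)

At 180 min the flask held 86.1% as isomer of the product B against 9.29% as target, and that step relaxes with a half-life of 3.26 min, short against 3.0 h. So the plateau was a balance, not a used-up consumer. The neighbouring flask is the same charge read at 50 min, later than my read half-life, so the standing share puts its target at 9.44%. That neighbour holds 9.23%.

The runs stem from a simulated flask on assumed constants, and the scatter is random.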